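The tetrahydrofuran ring (O1, C2–C5) carries two one-carbon arms, C9 on C3 and C7' on C4. They are cis to each other and trans to the C2 syringyl group. That pattern is the footprint of a ketene on the C3=C4 bond of an (S)-2-aryl-2,5-dihydrofuran, which an enantioselective Heck arylation supplies. A single dichloroketene [2+2] addition, anti to the aryl group, forms C3–C9 and C4–C7', closes a cis-fused cyclobutanone and sets C3 and C4. Later scission of C9–C7' leaves an acid and a masked aldehyde. The precursor holds its phenol as a diethylcarbamate, which tempers the arene and survives hydrogenolysis.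

Key step: step 5

Labels: O1, C2 (aryl), C3, C4 and C5 are the ring atoms. C9 is the carbon on C3 and C7' is the carbon on C4. Ar = 4-(N,N-diethylcarbamoyloxy)-3,5-dimethoxyphenyl.

Assumption: the (R)-tert-butyl phosphinooxazoline is assigned to the (S)-dihydrofuran by analogy with simple aryl triflates, for which the (S)-ligand leads to the (R) series; both ligand enantiomers are commercial, so a reversed sense would be corrected without changing the route.

Step 1
Reactants: 1 2,6-dimethoxyphenol (syringol)
Product: 2 2,6-dimethoxyphenyl N,N-diethylcarbamate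
Conditions: NaH, Et2NCOCl, THF, 0 → 65 °C
Reagents that add atoms: N,N-diethylcarbamoyl chloride, CCN(CC)C(=O)Cl
Why: O-carbamoylation of the sodium phenoxide is a routine phenol protection, and the diethylcarbamate is chosen because it withdraws electron density from the ring, withstands aqueous base, Grignard reagents and hydrogenolysis, and is removed by LiAlH4 in a step that the route needs anyway.

Step 2
Reactants: 2 2,6-dimethoxyphenyl N,N-diethylcarbamate
Product: 4 4-hydroxy-2,6-dimethoxyphenyl N,N-diethylcarbamate, via aryl pinacol boronate 3 (not isolated)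
Conditions: [Ir(OMe)(cod)]2 (1.5 mol %), dtbpy (3 mol %), B2pin2 (0.6 equiv), THF, 80 °C; then KHSO5 (Oxone), acetone/H2O, rt
Reagents that add atoms: bis(pinacolato)diboron, CC1(C)OB(OC1(C)C)B1OC(C)(C)C(C)(C)O1 (boryl group of 3); potassium peroxymonosulfate, [K+].[O-]S(=O)(=O)OO (phenol oxygen)
Why: iridium-catalysed C–H borylation is governed by sterics, so in this 1,2,3-trisubstituted arene only the C–H para to the carbamate (the one without an ortho substituent) should react, and oxidation of the crude boronate in the same flask is the established borylation/oxidation route to phenols.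

Step 3
Reactants: 4 4-hydroxy-2,6-dimethoxyphenyl N,N-diethylcarbamate
Product: 5 4-(N,N-diethylcarbamoyloxy)-3,5-dimethoxyphenyl trifluoromethanesulfonate
Conditions: PhNTf2, Et3N, CH2Cl2, rt
Reagents that add atoms: N-phenylbis(trifluoromethanesulfonimide), O=S(=O)(N(c1ccccc1)S(=O)(=O)C(F)(F)F)C(F)(F)F
Why: sulfonylation of the unhindered phenol with the mild triflyl donor PhNTf2 is standard and leaves the carbamate untouched.

Step 4
Reactants: 5 aryl triflate; 6 2,3-dihydrofuran
Product: 7 4-[(2S)-2,5-dihydrofuran-2-yl]-2,6-dimethoxyphenyl N,N-diethylcarbamate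
Conditions: Pd2(dba)3 (2.5 mol %), (R)-tBu-PHOX (6 mol %), iPr2NEt, 6 (5 equiv), THF, 70 °C
Reagents that add atoms: none
Why: enantioselective intermolecular Heck reaction, in which oxidative addition of the triflate to zerovalent palladium gives a cationic aryl complex, the P,N ligand selects the enantioface of 6 during migratory insertion (aryl to the carbon next to oxygen, which becomes C2 with S configuration), and syn β-hydride elimination followed by the fast alkene release typical of phosphinooxazoline catalysts leaves the C3=C4 isomer without double-bond migration.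

Step 5
Reactants: 7 (S)-2-Ar-2,5-dihydrofuran; 8 trichloroacetyl chloride
Product: 10 (1R,4S,5S)-4-Ar-7,7-dichloro-3-oxabicyclo[3.2.0]heptan-6-one (cis-fused; carbonyl carbon C9 on C3; CCl2 carbon C7' on C4; cyclobutanone trans to Ar), via dichloroketene 9 (not isolated)
Conditions: 8 (slow addition), Zn–Cu couple, DME, Et2O, ultrasound, 20 °C
Reagents that add atoms: none
Why: Zinc dechlorinates 8 to dichloroketene 9, which adds to C3=C4 in a concerted but asynchronous [2+2] process (alkene suprafacial, ketene antarafacial) in which the bond from the electrophilic carbonyl carbon runs ahead of the bond from the CCl2 terminus; the closest known reactions are the dichloroketene additions to cyclopentene and to 2,5-dihydrofuran itself. The cyclobutanone ring is closed by intermolecular annulation, with both new bonds (C3–C9 and C4–C7') reaching the same alkene face, so only a cis ring fusion is possible. C3 and C4 are both controlled by the C2 stereocentre, because the aryl group shields its own face and the ketene arrives anti to it, which should give the (1R,4S,5S) adduct. The step needs regioselectivity: the leading bond should go to C3, because the positive charge that then builds on C4 lies next to C5H2 and not next to C2 (which carries O1 and an acceptor-substituted aryl group), and the bulky CCl2 end thereby also meets the less crowded alkene carbon. It also needs chemoselectivity against acylative or Lewis-acid opening of the allylic, benzylic C2–O1 bond and against attack of O1 on the ketene, which the carbamate (a much weaker donor than an alkyl ether or free phenol), the slow addition of 8 and DME as a trap for ZnCl2 are meant to secure.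

Step 6
Reactants: 10 dichlorocyclobutanone
Product: 12 (3aR,6S,6aS)-6-Ar-3-hydroxytetrahydro-1H,3H-furo[3,4-c]furan-1-one (cis-fused lactol; both C3 epimers; C1 = C9 and C3 = C7'), via dichloromethyl acid 11 (not isolated)
Conditions: LiOH (3 equiv), dioxane/H2O, 5 °C; then AcOH to pH 5, 90 °C
Reagents that add atoms: lithium hydroxide, [Li+].[OH-]; water, O
Why: haloform-type (retro-Claisen) cleavage, in which hydroxide adds to the strained, chlorine-activated carbonyl and expels the dichloromethyl carbanion so that C9–C7' breaks, the resulting carboxylate protects C3 from enolisation, and in the acetate buffer the cis carboxylate displaces chloride from CHCl2 (neighbouring-group-assisted hydrolysis of a geminal dichloride) to give the lactol, whose closed form shields C4 from epimerisation and from β-elimination of O1.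

Step 7
Reactants: 13 4-bromo-2-methoxyphenol
Product: 14 1-(benzyloxy)-4-bromo-2-methoxybenzene
Conditions: BnBr, K2CO3, acetone, reflux
Reagents that add atoms: benzyl bromide, BrCc1ccccc1
Why: Williamson ether synthesis masks the acidic phenol before metalation, with a group that step 9 removes at no extra cost.

Step 8
Reactants: 12 lactol; 14 1-(benzyloxy)-4-bromo-2-methoxybenzene
Product: 17 (3aR,6S,6aS)-6-Ar-3-(4-benzyloxy-3-methoxyphenyl)tetrahydro-1H,3H-furo[3,4-c]furan-1-one (both C3 epimers), via aryl Grignard reagent 15 (not isolated), via hydroxy acid 16 (not isolated)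
Conditions: 14, Mg, THF, reflux; then 12 (0.4 equiv), THF, −78 → 0 °C; 1 M HCl; PPTS (cat.), CH2Cl2, rt
Reagents that add atoms: magnesium, [Mg] (present only in intermediate 15)
Why: Grignard addition to a pseudo-acid, as known for hydroxyphthalides and γ-hydroxybutyrolactones, in which the first equivalent of 15 deprotonates 12 and opens it to the magnesium carboxylate aldehyde, the second adds to C7' faster than it enolises C4, and mild acid closes the cis hydroxy acid 16 to the lactone, the new centre at C7' being of no consequence because step 9 erases it.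

Step 9
Reactants: 17 bicyclic lactone
Product: 18 (2S,3S,4R)-2-Ar-4-(4-hydroxy-3-methoxybenzyl)tetrahydrofuran-3-carboxylic acid
Conditions: H2 (3 bar), Pd/C (10 %), EtOAc/AcOH, rt
Reagents that add atoms: none
Why: catalytic hydrogenolysis removes the benzyl ether and the benzylic acyloxy bond C7'–O of what is then a 4-hydroxybenzylic lactone, whereas C2–O1 is an ether bond (poorer leaving group) on an arene kept electron-poor by the carbamate and should stay, and no ring stereocentre is touched.

Step 10
Reactants: 18 carboxylic acid
Product: 19 4-[(2S,3R,4R)-4-(4-hydroxy-3-methoxybenzyl)-3-(hydroxymethyl)tetrahydrofuran-2-yl]-2,6-dimethoxyphenol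
Conditions: LiAlH4, THF, 0 → 65 °C
Reagents that add atoms: none
Why: LiAlH4 reduces the carboxylic acid to the C9 primary alcohol and cleaves the aryl carbamate reductively to the phenol, both standard hydride reductions that leave C2, C3 and C4 unchanged.

Step 11
Reactants: 19 triol; 20 (E)-ferulic acid
Product: 21 [(2S,3R,4R)-2-(4-hydroxy-3,5-dimethoxyphenyl)-4-(4-hydroxy-3-methoxybenzyl)tetrahydrofuran-3-yl]methyl (E)-3-(4-hydroxy-3-methoxyphenyl)prop-2-enoate (target)
Conditions: PPh3, DIAD, THF, 0 °C → rt
Reagents that add atoms: none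
Why: Mitsunobu esterification pairs the only aliphatic alcohol with the carboxylic acid, which is far more acidic than any of the three phenols and is therefore the pronucleophile that the betaine deprotonates (a chemoselectivity known for unprotected phenolic acids and phenolic alcohols), while C9 is not stereogenic and the E alkene is not affected.

Compound list
1 | 2,6-dimethoxyphenol | COc1cccc(OC)c1O | starting material
2 | 2,6-dimethoxyphenyl N,N-diethylcarbamate | CCN(CC)C(=O)Oc1c(OC)cccc1OC | intermediate
3 | 2,6-dimethoxy-4-(4,4,5,5-tetramethyl-1,3,2-dioxaborolan-2-yl)phenyl N,N-diethylcarbamate (not isolated) | CCN(CC)C(=O)Oc1c(OC)cc(cc1OC)B1OC(C)(C)C(C)(C)O1 | intermediate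
4 | 4-hydroxy-2,6-dimethoxyphenyl N,N-diethylcarbamate | CCN(CC)C(=O)Oc1c(OC)cc(O)cc1OC | intermediate
5 | 4-(N,N-diethylcarbamoyloxy)-3,5-dimethoxyphenyl trifluoromethanesulfonate | CCN(CC)C(=O)Oc1c(OC)cc(OS(=O)(=O)C(F)(F)F)cc1OC | intermediate
6 | 2,3-dihydrofuran | C1=COCC1 | starting material
7 | 4-[(2S)-2,5-dihydrofuran-2-yl]-2,6-dimethoxyphenyl N,N-diethylcarbamate | C1=CCO[C@@H]1c1cc(OC)c(OC(=O)N(CC)CC)c(OC)c1 | intermediate
8 | trichloroacetyl chloride | ClC(Cl)(Cl)C(=O)Cl | starting material
9 | dichloroketene (not isolated) | ClC(Cl)=C=O | intermediate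
10 | (1R,4S,5S)-4-Ar-7,7-dichloro-3-oxabicyclo[3.2.0]heptan-6-one | O=C1[C@H]2[C@@H](C1(Cl)Cl)CO[C@@H]2c1cc(OC)c(OC(=O)N(CC)CC)c(OC)c1 | intermediate
11 | (2S,3S,4R)-2-Ar-4-(dichloromethyl)tetrahydrofuran-3-carboxylic acid (not isolated) | OC(=O)[C@H]1[C@@H](C(Cl)Cl)CO[C@@H]1c1cc(OC)c(OC(=O)N(CC)CC)c(OC)c1 | intermediate
12 | (3aR,6S,6aS)-6-Ar-3-hydroxytetrahydro-1H,3H-furo[3,4-c]furan-1-one, lactol epimers | O=C1[C@H]2[C@@H](C(O)O1)CO[C@@H]2c1cc(OC)c(OC(=O)N(CC)CC)c(OC)c1 | intermediate
13 | 4-bromo-2-methoxyphenol | COc1cc(Br)ccc1O | starting material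
14 | 1-(benzyloxy)-4-bromo-2-methoxybenzene | COc1cc(Br)ccc1OCc1ccccc1 | intermediate
15 | [4-(benzyloxy)-3-methoxyphenyl]magnesium bromide (not isolated) | COc1cc([Mg]Br)ccc1OCc1ccccc1 | intermediate
16 | (2S,3S,4R)-2-Ar-4-[(4-benzyloxy-3-methoxyphenyl)(hydroxy)methyl]tetrahydrofuran-3-carboxylic acid, carbinol epimers (not isolated) | OC(=O)[C@H]1[C@@H](C(O)c2ccc(OCc3ccccc3)c(OC)c2)CO[C@@H]1c1cc(OC)c(OC(=O)N(CC)CC)c(OC)c1 | intermediate
17 | (3aR,6S,6aS)-6-Ar-3-(4-benzyloxy-3-methoxyphenyl)tetrahydro-1H,3H-furo[3,4-c]furan-1-one, C3 epimers | O=C1[C@H]2[C@@H](C(O1)c1ccc(OCc3ccccc3)c(OC)c1)CO[C@@H]2c1cc(OC)c(OC(=O)N(CC)CC)c(OC)c1 | intermediate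
18 | (2S,3S,4R)-2-Ar-4-(4-hydroxy-3-methoxybenzyl)tetrahydrofuran-3-carboxylic acid | OC(=O)[C@H]1[C@@H](Cc2ccc(O)c(OC)c2)CO[C@@H]1c1cc(OC)c(OC(=O)N(CC)CC)c(OC)c1 | intermediate
19 | 4-[(2S,3R,4R)-4-(4-hydroxy-3-methoxybenzyl)-3-(hydroxymethyl)tetrahydrofuran-2-yl]-2,6-dimethoxyphenol | OC[C@H]1[C@@H](Cc2ccc(O)c(OC)c2)CO[C@@H]1c1cc(OC)c(O)c(OC)c1 | intermediate
20 | (E)-ferulic acid | COc1cc(/C=C/C(=O)O)ccc1O | starting material
21 | CNP0289934.1, the (2S,3R,4R) C9 ferulate | COc1cc(/C=C/C(=O)OC[C@H]2[C@@H](Cc3ccc(O)c(OC)c3)CO[C@@H]2c2cc(OC)c(O)c(OC)c2)ccc1O | target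

Total step count: 11. Longest linear sequence: 10 steps (steps 1–6 and 8–11); step 7 is a one-step branch.

Steps most likely to fail

**Step 5.**
- Process at risk: loss of regiocontrol in the cycloaddition, with the carbonyl carbon of the ketene bonding to C4 instead of C3. The two alkene carbons differ only through their allylic neighbours. Facial control should hold in either case.
- Fallback: the two arms exchange their roles, so that the other orientation of the ketene also serves. It sets out from 7, whose cycloaddition then delivers the isomeric adduct (1S,2S,5R)-2-Ar-7,7-dichloro-3-oxabicyclo[3.2.0]heptan-6-one F1 with the same cis, anti stereochemistry. The LiOH/AcOH protocol of step 6 should give the isomeric lactol F2, with the acid carbon on C4 and the masked aldehyde on C3. NaBH4 in aqueous EtOH followed by acidification should give the cis-fused lactone F3, in which C9 already stands at the alcohol level. One equivalent of 15 at −78 °C adds to the lactone carbonyl to give the keto alcohol F4, in equilibrium with its cyclic hemiketal. H2 over Pd/C in EtOAc/AcOH removes the benzyl group and takes the electron-rich aryl ketone down to the methylene group, giving the carbamate-protected alcohol F5. LiAlH4 as in step 10 frees the phenol, and the sequence comes back to the route at 19.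

**Step 6.**
- Process at risk: slow unmasking of the dichloromethyl group. Competing processes are loss of HCl by elimination, semibenzilic ring contraction in the hydroxide stage, and epimerisation at C4 through the open aldehyde.
- Fallback: oxidative instead of nucleophilic cleavage of C9–C7'. It sets out from 10. Zn in AcOH removes both chlorines to give the cyclobutanone F6. LDA/TMSCl at −78 °C enolises towards the C7' methylene group, because a double bond to the ring-fusion carbon C3 would be badly strained, and gives the silyl enol ether F7. Ozonolysis (O3, CH2Cl2/MeOH, −78 °C, then Me2S) cuts C9=C7' to the acid and the aldehyde, which close on work-up, and the sequence comes back at 12.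

**Step 9.**
- Process at risk: over-reduction by hydrogenolysis of the second benzylic bond C2–O1 (opening of the tetrahydrofuran ring), or a stalled cleavage of the lactone.
- Fallback: ionic instead of catalytic reduction. It sets out from 17. Et3SiH and CF3CO2H in CH2Cl2 at −20 to 0 °C should ionise only C7'–O, because that cation is stabilised by the 4-benzyloxy-3-methoxyphenyl group while the carbamate-bearing ring disfavours ionisation at C2. Hydride capture gives the O-benzyl acid F8. A short hydrogenolysis (H2, 1 bar, Pd/C, EtOAc) then removes only the benzyl ether, and the sequence comes back at 18.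

Further compounds
F1 | step 5 | (1S,2S,5R)-2-Ar-7,7-dichloro-3-oxabicyclo[3.2.0]heptan-6-one | ClC1(Cl)[C@H]2[C@@H](C1=O)CO[C@@H]2c1cc(OC)c(OC(=O)N(CC)CC)c(OC)c1
F2 | step 5 | (3aS,4S,6aR)-4-Ar-3-hydroxytetrahydro-1H,3H-furo[3,4-c]furan-1-one, lactol epimers | OC1[C@H]2[C@@H](C(=O)O1)CO[C@@H]2c1cc(OC)c(OC(=O)N(CC)CC)c(OC)c1
F3 | step 5 | (3aR,4S,6aR)-4-Ar-tetrahydro-1H,3H-furo[3,4-c]furan-1-one | C1[C@H]2[C@@H](C(=O)O1)CO[C@@H]2c1cc(OC)c(OC(=O)N(CC)CC)c(OC)c1
F4 | step 5 | (2S,3R,4R)-2-Ar-4-(4-benzyloxy-3-methoxybenzoyl)-3-(hydroxymethyl)tetrahydrofuran | OC[C@H]1[C@@H](C(=O)c2ccc(OCc3ccccc3)c(OC)c2)CO[C@@H]1c1cc(OC)c(OC(=O)N(CC)CC)c(OC)c1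
F5 | step 5 | (2S,3R,4R)-2-Ar-4-(4-hydroxy-3-methoxybenzyl)-3-(hydroxymethyl)tetrahydrofuran | OC[C@H]1[C@@H](Cc2ccc(O)c(OC)c2)CO[C@@H]1c1cc(OC)c(OC(=O)N(CC)CC)c(OC)c1
F6 | step 6 | (1R,4S,5S)-4-Ar-3-oxabicyclo[3.2.0]heptan-6-one | O=C1[C@H]2[C@@H](C1)CO[C@@H]2c1cc(OC)c(OC(=O)N(CC)CC)c(OC)c1
F7 | step 6 | trimethylsilyl enol ether of F6 with the C9=C7' double bond | C[Si](C)(C)OC=1[C@H]2[C@@H](C=1)CO[C@@H]2c1cc(OC)c(OC(=O)N(CC)CC)c(OC)c1
F8 | step 9 | (2S,3S,4R)-2-Ar-4-(4-benzyloxy-3-methoxybenzyl)tetrahydrofuran-3-carboxylic acid | OC(=O)[C@H]1[C@@H](Cc2ccc(OCc3ccccc3)c(OC)c2)CO[C@@H]1c1cc(OC)c(OC(=O)N(CC)CC)c(OC)c1
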